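**Plan**

Numbering: seven-membered ring C1(O-aroyl)–C2–C3(Me)(OH)–C4–C5–C6–C10(i-Pr); five-membered ring C5–C9–C8(Me)–C7–C6, epoxide on C8–C9.
Retrosynthesis: cut the C1–O ester bond, the C8–C9 epoxide and C3–CH3; then cut C2–C3 and C3–C4 together at one dithiane carbon; then the terminal epoxide C1–C2, C8–CH3, C5–C4 and C6–C10.
Enabling feature: C3 is a carbonyl-level carbon of the seven-membered ring flanked by two methylenes, C2 (next to the C1 carbinol) and C4 (next to ring-fusion C5), so a single acyl-anion carbon can be joined to an epoxide terminus and to a primary halide.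
Forward: the five-membered ring comes from (R)-4-silyloxycyclopentenone and receives the C10/C1 arm and the C4 arm; the seven-membered ring is then closed by a silyl-dithiane anion relay; methyl addition, epoxidation and acylation finish the target.
Stereochemistry: C6 from the enone stereocentre (anti Michael addition), C5 by anti conjugate addition, C10 by lactone equilibration, C1 by CBS reduction, C3 by addition anti to the axial C1 silyloxy group, C8/C9 by a chiral dioxirane.

Key step: step 12

Remark: enone 3 and the L-fructose-derived Shi ketone are taken as purchasable; compounds 4–11 are carried as C10 epimer mixtures that step 7 converges; descriptors of the bicyclic compounds 23–27, 32 and 33 refer to the numbering above.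

**Step 1**
Reactants: 1 methyl 3-methylbutanoate
Product: 2 (1-methoxy-3-methylbut-1-enyloxy)trimethylsilane (E/Z mixture)
Conditions: LiN(i-Pr)2, THF, −78 °C; Me3SiCl, −78 °C → rt
Reagents that add atoms: chlorotrimethylsilane, C[Si](C)(C)Cl
Why: Kinetic ester enolisation and O-silylation give the silyl ketene acetal; its geometry does not matter because C10 is equilibrated in step 7.

**Step 2**
Reactants: 2 (1-methoxy-3-methylbut-1-enyloxy)trimethylsilane; 3 (R)-4-(tert-butyldimethylsilyloxy)cyclopent-2-en-1-one
Product: 5 methyl 2-[(1S,2R)-2-(tert-butyldimethylsilyloxy)-4-oxocyclopentyl]-3-methylbutanoate (C10 epimers), via trimethylsilyl enol ether 4 (not isolated)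
Conditions: Tf2NH (2 mol %), CH2Cl2, −78 °C; then 1 M HCl, THF, 0 °C
Reagents that add atoms: none
Why: Mukaiyama–Michael addition in which the silyl-activated enone is attacked at C6 on the face anti to the neighbouring C5 silyloxy group, which fixes C6, while C10 forms unselectively and is corrected later.

**Step 3**
Reactants: 5 methyl 2-[(1S,2R)-2-(tert-butyldimethylsilyloxy)-4-oxocyclopentyl]-3-methylbutanoate
Product: 6 methyl 3-methyl-2-[(1R)-4-oxocyclopent-2-en-1-yl]butanoate (C10 epimers)
Conditions: DBU, CH2Cl2, 0 °C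
Reagents that add atoms: none
Why: E1cB β-elimination: DBU enolises toward C9 and expels the C5 silyloxy group, giving the 4-substituted cyclopentenone (C8=O, C9=C5) in which C6 keeps its configuration.

**Step 4**
Reactants: 6 methyl 3-methyl-2-[(1R)-4-oxocyclopent-2-en-1-yl]butanoate
Product: 8 methyl 2-[(1S,2S)-2-{[dimethyl(propan-2-yloxy)silyl]methyl}-4-(trifluoromethanesulfonyloxy)cyclopent-3-en-1-yl]-3-methylbutanoate (C10 epimers), via chloromagnesium enolate 7 (not isolated)
Conditions: (i-PrO)Me2SiCH2MgCl, CuI (10 mol %), THF, −78 → −40 °C; then Comins' reagent, −78 → 0 °C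
Reagents that add atoms: (isopropoxydimethylsilyl)methylmagnesium chloride, CC(C)O[Si](C)(C)C[Mg]Cl; N-(5-chloropyridin-2-yl)bis(trifluoromethanesulfonyl)imide (Comins' reagent), Clc1ccc(nc1)N(S(=O)(=O)C(F)(F)F)S(=O)(=O)C(F)(F)F
Why: Copper-catalysed conjugate addition of the hydroxymethyl-anion equivalent enters C5 anti to the C6 side chain (trans, sets C5), and O-triflation of the regio-defined enolate locks the double bond at C8=C9.

**Step 5**
Reactants: 8 the enol triflate from step 4
Product: 9 methyl 2-[(1S,2S)-2-{[dimethyl(propan-2-yloxy)silyl]methyl}-4-methylcyclopent-3-en-1-yl]-3-methylbutanoate (C10 epimers)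
Conditions: Me2Zn, Pd(PPh3)4 (5 mol %), THF, 0 °C → rt
Reagents that add atoms: dimethylzinc, C[Zn]C
Why: Negishi cross-coupling of the alkenyl triflate installs the C8 methyl group without moving the double bond and tolerates the ester and the alkoxysilane.

**Step 6**
Reactants: 9 the silylmethyl cyclopentene from step 5
Product: 10 methyl 2-[(1R,2S)-2-(hydroxymethyl)-4-methylcyclopent-3-en-1-yl]-3-methylbutanoate (C10 epimers)
Conditions: 30% H2O2, KF, KHCO3, THF/MeOH, rt
Reagents that add atoms: hydrogen peroxide, OO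
Why: Tamao oxidation converts the C4–Si bond into C4–OH, and basic peroxide leaves the trisubstituted alkene and the ester alone.

**Step 7**
Reactants: 10 methyl 2-[(1R,2S)-2-(hydroxymethyl)-4-methylcyclopent-3-en-1-yl]-3-methylbutanoate
Product: 12 (4S,4aR,7aS)-6-methyl-4-(propan-2-yl)-4,4a,5,7a-tetrahydrocyclopenta[c]pyran-3(1H)-one, via lactone C10-epimer mixture 11 (not isolated)
Conditions: t-BuOK (0.3 equiv), THF, 5 Å MS, rt; then AcOH
Reagents that add atoms: none
Why: Alkoxide-catalysed lactonisation closes the trans-fused δ-lactone and the same base equilibrates C10 through the lactone enolate, where the isopropyl group should settle equatorial and cis to H6, the required configuration (thermodynamic control).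

**Step 8**
Reactants: 12 the trans-fused lactone
Product: 13 (2S)-2-[(1R,2S)-2-(hydroxymethyl)-4-methylcyclopent-3-en-1-yl]-N-methoxy-N,3-dimethylbutanamide
Conditions: MeNH(OMe)·HCl, AlMe3, CH2Cl2, 0 °C → rt
Reagents that add atoms: N,O-dimethylhydroxylamine hydrochloride, CNOC.Cl
Why: Weinreb aminolysis of the lactone by the non-basic aluminium amide frees the C4 alcohol and makes C1 a mono-acylating group without disturbing C10.

**Step 9**
Reactants: 13 the hydroxy Weinreb amide
Product: 14 (2S)-2-[(1S,2S)-2-(chloromethyl)-4-methylcyclopent-3-en-1-yl]-N-methoxy-N,3-dimethylbutanamide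
Conditions: PPh3, CCl4, CH2Cl2, 40 °C
Reagents that add atoms: tetrachloromethane, ClC(Cl)(Cl)Cl
Why: Appel reaction (SN2 at primary C4); any O-alkyl imidate formed by amide participation is opened by chloride at the same carbon or reverts to lactone 12 on work-up, which can be recycled.

**Step 10**
Reactants: 14 the chloro Weinreb amide
Product: 16 (3S)-1-chloro-3-[(1S,2S)-2-(chloromethyl)-4-methylcyclopent-3-en-1-yl]-4-methylpentan-2-one, via lithium hemiaminal alkoxide 15 (not isolated)
Conditions: ICH2Cl, MeLi·LiBr, THF, −78 °C; then aq. NH4Cl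
Reagents that add atoms: chloroiodomethane, ClCI
Why: Carbenoid acylation: chloromethyllithium formed by iodine–lithium exchange adds once to the Weinreb amide, and the chelated tetrahedral adduct releases the α-chloroketone only on work-up.

**Step 11**
Reactants: 16 the chloromethyl ketone
Product: 18 (2S)-2-{(1S)-1-[(1S,2S)-2-(chloromethyl)-4-methylcyclopent-3-en-1-yl]-2-methylpropyl}oxirane, via chlorohydrin 17 (not isolated)
Conditions: (S)-2-methyl-CBS-oxazaborolidine (20 mol %), catecholborane, toluene, −78 → −40 °C; then 2 M NaOH, MeOH, rt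
Reagents that add atoms: none
Why: Corey–Bakshi–Shibata reduction: the (S)-oxazaborolidine reads CH2Cl as the small and the branched C10 residue as the large group and should give the (S)-chlorohydrin under reagent control (catecholborane spares the alkene), after which hydroxide closes the epoxide by Williamson displacement without touching C1.

**Step 12**
Reactants: 18 the epoxy chloride from step 11; 19 2-(tert-butyldimethylsilyl)-1,3-dithiane
Product: 23 (1R,5S,6R,10S) trans-fused hydroazulene with C1 tert-butyldimethylsilyl ether, C3 spiro-1,3-dithiane, C8=C9 alkene, 8-methyl and 10-isopropyl groups, via 2-lithio-2-silyl-1,3-dithiane 20 (not isolated), via lithium alkoxide 21 (not isolated), via relayed dithianyl anion 22 (not isolated)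
Conditions: 19, t-BuLi, Et2O, −78 → −45 °C; 18, Et2O, −78 → −25 °C; then HMPA, THF (0.01 M), −78 °C → rt
Reagents that add atoms: none
Why: Anion-relay annulation: lithiated silyl dithiane 20 opens the terminal epoxide of 18 at C2 in ether (C2–C3) to give alkoxide 21; HMPA then triggers a 1,4-Brook rearrangement that moves silicon to the C1 oxygen and regenerates a dithiane anion 22, which displaces the primary C4 chloride (C3–C4). The closest known reactions are the silyl-dithiane linchpin couplings of epoxides with alkyl halides, their ring-forming variants with epoxy sulfonates and bis-epoxides, and the Corey–Seebach cycloalkylation of chloroalkyl dithianes. The seven-membered ring closes in a 7-exo-tet mode, with the trans C5 and C6 arms on the cyclopentene holding C3 and C4 within reach. No stereocentre is created: C1 keeps its configuration because attack is at C2, and C5, C6 and C10 are not involved. The selectivity needed is epoxide before chloride, secured by the bulky silyl anion in a weakly coordinating solvent at low temperature, which reacts with the lithium-activated epoxide but not with the β-branched primary chloride. The second anion appears only after HMPA is added, when high dilution favours ring closure over intermolecular alkylation.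

**Step 13**
Reactants: 23 the spiro-dithiane silyl ether
Product: 24 (1R,5S,6R,10S) trans-fused hydroazulen-3-one with C1 tert-butyldimethylsilyl ether
Conditions: MeI, CaCO3, MeCN/H2O (9:1), 45 °C
Reagents that add atoms: water, O
Why: Alkylative dithiane hydrolysis (S-methylation, then hydrolysis) under buffered neutral conditions unmasks the C3 ketone and leaves the silyl ether and the alkene untouched.

**Step 14**
Reactants: 24 the C3 ketone
Product: 25 (1R,3R,5S,6R,10S) C3 tertiary alcohol (3-methyl, 3-hydroxy) with C1 tert-butyldimethylsilyl ether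
Conditions: MeLi, CeCl3, THF, −78 °C
Reagents that add atoms: methyllithium, [Li]C
Why: Organocerium 1,2-addition: with the C10 isopropyl group equatorial the cis C1 silyloxy group is axial and screens the α face of the 1,3-related carbonyl, so methyl should enter from the β face and place the C3 hydroxyl cis to the C1 oxygen, while the weakly basic reagent avoids enolisation and β-elimination.

**Step 15**
Reactants: 25 the tertiary alcohol
Product: 26 (1R,3R,5S,6R,8R,9S,10S) 8,9-epoxide with C1 tert-butyldimethylsilyl ether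
Conditions: L-fructose-derived Shi ketone (30 mol %), KHSO5 (as Oxone), K2CO3, Bu4NHSO4, MeCN/dimethoxymethane/aq. Na2B4O7 buffer (pH 10.5), 0 °C
Reagents that add atoms: potassium peroxymonosulfate, [K+].[O-]S(=O)(=O)OO
Why: Shi asymmetric epoxidation: the chiral dioxirane meets the trisubstituted C8=C9 alkene in a spiro transition state and, by analogy with 1-substituted cycloalkenes, this ketone enantiomer should deliver oxygen to the α face (syn to C4), setting C8 and C9 under reagent control over a weak substrate bias.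

**Step 16**
Reactants: 26 the epoxy silyl ether
Product: 27 (1R,3R,5S,6R,8R,9S,10S) epoxy 1,3-diol
Conditions: Bu4NF, THF, rt → 50 °C
Reagents that add atoms: none
Why: Fluoride-mediated desilylation frees the C1 alcohol, and the C3 hydroxyl cannot open the epoxide because both sit on the α face.

**Step 17**
Reactants: 28 3-hydroxy-4-methoxybenzoic acid (isovanillic acid)
Product: 30 3-(tert-butyldimethylsilyloxy)-4-methoxybenzoic acid, via bis-silylated isovanillic acid 29 (not isolated)
Conditions: t-BuMe2SiCl, imidazole, DMF, rt; then AcOH/THF/H2O, rt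
Reagents that add atoms: tert-butyldimethylsilyl chloride, CC(C)(C)[Si](C)(C)Cl
Why: Exhaustive silylation followed by selective hydrolysis of the labile silyl ester leaves the phenol masked as its silyl ether.

**Step 18**
Reactants: 27 the epoxy diol; 30 3-(tert-butyldimethylsilyloxy)-4-methoxybenzoic acid
Product: 32 C1 3-(tert-butyldimethylsilyloxy)-4-methoxybenzoate of 27, via mixed Yamaguchi anhydride 31 (not isolated)
Conditions: 2,4,6-Cl3C6H2COCl, Et3N, THF, rt; then 27, DMAP, toluene, rt → 40 °C
Reagents that add atoms: none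
Why: Yamaguchi esterification: the mixed anhydride with DMAP acylates the hindered secondary C1 alcohol, while the tertiary C3 alcohol is too hindered to compete and the epoxide is inert to the basic medium.

**Step 19**
Reactants: 32 the silyl-protected ester
Product: 33 the target, (1R,3R,5S,6R,8R,9S,10S) C1 3-hydroxy-4-methoxybenzoate
Conditions: Bu4NF, AcOH, THF, 0 °C
Reagents that add atoms: none
Why: Buffered fluoride cleavage of the aryl silyl ether is fast at 0 °C and should leave the benzoate, the tertiary alcohol and the epoxide intact.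

**Compound list**

1 | methyl 3-methylbutanoate | COC(=O)CC(C)C | starting material
2 | (1-methoxy-3-methylbut-1-enyloxy)trimethylsilane (E/Z mixture) | COC(O[Si](C)(C)C)=CC(C)C | intermediate
3 | (R)-4-(tert-butyldimethylsilyloxy)cyclopent-2-en-1-one | CC(C)(C)[Si](C)(C)O[C@H]1C=CC(=O)C1 | starting material
4 | methyl 2-[(1S,5R)-5-(tert-butyldimethylsilyloxy)-3-(trimethylsilyloxy)cyclopent-2-en-1-yl]-3-methylbutanoate (C10 epimers) | COC(=O)C(C(C)C)[C@@H]1C=C(O[Si](C)(C)C)C[C@H]1O[Si](C)(C)C(C)(C)C | intermediate
5 | methyl 2-[(1S,2R)-2-(tert-butyldimethylsilyloxy)-4-oxocyclopentyl]-3-methylbutanoate (C10 epimers) | COC(=O)C(C(C)C)[C@@H]1CC(=O)C[C@H]1O[Si](C)(C)C(C)(C)C | intermediate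
6 | methyl 3-methyl-2-[(1R)-4-oxocyclopent-2-en-1-yl]butanoate (C10 epimers) | COC(=O)C(C(C)C)[C@@H]1CC(=O)C=C1 | intermediate
7 | chloromagnesium enolate of the conjugate adduct (O–MgCl in place of O–Tf in 8) | COC(=O)C(C(C)C)[C@@H]1CC(O[Mg]Cl)=C[C@H]1C[Si](C)(C)OC(C)C | intermediate
8 | methyl 2-[(1S,2S)-2-{[dimethyl(propan-2-yloxy)silyl]methyl}-4-(trifluoromethanesulfonyloxy)cyclopent-3-en-1-yl]-3-methylbutanoate (C10 epimers) | COC(=O)C(C(C)C)[C@@H]1CC(OS(=O)(=O)C(F)(F)F)=C[C@H]1C[Si](C)(C)OC(C)C | intermediate
9 | methyl 2-[(1S,2S)-2-{[dimethyl(propan-2-yloxy)silyl]methyl}-4-methylcyclopent-3-en-1-yl]-3-methylbutanoate (C10 epimers) | COC(=O)C(C(C)C)[C@@H]1CC(C)=C[C@H]1C[Si](C)(C)OC(C)C | intermediate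
10 | methyl 2-[(1R,2S)-2-(hydroxymethyl)-4-methylcyclopent-3-en-1-yl]-3-methylbutanoate (C10 epimers) | COC(=O)C(C(C)C)[C@@H]1CC(C)=C[C@H]1CO | intermediate
11 | (4aR,7aS)-6-methyl-4-(propan-2-yl)-4,4a,5,7a-tetrahydrocyclopenta[c]pyran-3(1H)-one, mixture of epimers at C4 (= C10) | O=C1OC[C@@H]2C=C(C)C[C@H]2C1C(C)C | intermediate
12 | (4S,4aR,7aS)-6-methyl-4-(propan-2-yl)-4,4a,5,7a-tetrahydrocyclopenta[c]pyran-3(1H)-one | O=C1OC[C@@H]2C=C(C)C[C@H]2[C@@H]1C(C)C | intermediate
13 | (2S)-2-[(1R,2S)-2-(hydroxymethyl)-4-methylcyclopent-3-en-1-yl]-N-methoxy-N,3-dimethylbutanamide | CON(C)C(=O)[C@@H](C(C)C)[C@@H]1CC(C)=C[C@H]1CO | intermediate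
14 | (2S)-2-[(1S,2S)-2-(chloromethyl)-4-methylcyclopent-3-en-1-yl]-N-methoxy-N,3-dimethylbutanamide | CON(C)C(=O)[C@@H](C(C)C)[C@@H]1CC(C)=C[C@H]1CCl | intermediate
15 | lithium alkoxide of the tetrahedral adduct of 14 with chloromethyllithium (N-methoxy-N-methyl hemiaminal) | [Li]OC(CCl)(N(C)OC)[C@@H](C(C)C)[C@@H]1CC(C)=C[C@H]1CCl | intermediate
16 | (3S)-1-chloro-3-[(1S,2S)-2-(chloromethyl)-4-methylcyclopent-3-en-1-yl]-4-methylpentan-2-one | ClCC(=O)[C@@H](C(C)C)[C@@H]1CC(C)=C[C@H]1CCl | intermediate
17 | (2S,3S)-1-chloro-3-[(1S,2S)-2-(chloromethyl)-4-methylcyclopent-3-en-1-yl]-4-methylpentan-2-ol | ClC[C@@H](O)[C@@H](C(C)C)[C@@H]1CC(C)=C[C@H]1CCl | intermediate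
18 | (2S)-2-{(1S)-1-[(1S,2S)-2-(chloromethyl)-4-methylcyclopent-3-en-1-yl]-2-methylpropyl}oxirane | ClC[C@H]1[C@@H](CC(C)=C1)[C@H](C(C)C)[C@H]2CO2 | intermediate
19 | 2-(tert-butyldimethylsilyl)-1,3-dithiane | CC(C)(C)[Si](C)(C)C1SCCCS1 | starting material
20 | 2-(tert-butyldimethylsilyl)-2-lithio-1,3-dithiane | CC(C)(C)[Si](C)(C)C1([Li])SCCCS1 | intermediate
21 | lithium (2R,3S)-1-[2-(tert-butyldimethylsilyl)-1,3-dithian-2-yl]-3-[(1S,2S)-2-(chloromethyl)-4-methylcyclopent-3-en-1-yl]-4-methylpentan-2-olate | [Li]O[C@H](CC1([Si](C)(C)C(C)(C)C)SCCCS1)[C@@H](C(C)C)[C@@H]2CC(C)=C[C@H]2CCl | intermediate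
22 | 2-lithio-1,3-dithiane carrying the chain of 21 with the C1 oxygen silylated (after 1,4-Brook shift) | CC(C)(C)[Si](C)(C)O[C@H](CC1([Li])SCCCS1)[C@@H](C(C)C)[C@@H]2CC(C)=C[C@H]2CCl | intermediate
23 | (1R,5S,6R,10S) trans-fused hydroazulene: C1 tert-butyldimethylsilyl ether, C3 spiro-1,3-dithiane, C8=C9, 8-methyl, 10-isopropyl | CC(C)(C)[Si](C)(C)O[C@@H]1CC2(SCCCS2)C[C@H]3[C@@H](CC(C)=C3)[C@@H]1C(C)C | intermediate
24 | (1R,5S,6R,10S) trans-fused hydroazulen-3-one with C1 tert-butyldimethylsilyl ether | CC(C)(C)[Si](C)(C)O[C@@H]1CC(=O)C[C@H]2[C@@H](CC(C)=C2)[C@@H]1C(C)C | intermediate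
25 | (1R,3R,5S,6R,10S) 3-hydroxy-3-methyl hydroazulene with C1 tert-butyldimethylsilyl ether | CC(C)(C)[Si](C)(C)O[C@@H]1C[C@](C)(O)C[C@H]2[C@@H](CC(C)=C2)[C@@H]1C(C)C | intermediate
26 | (1R,3R,5S,6R,8R,9S,10S) 8,9-epoxide of 25 | CC(C)(C)[Si](C)(C)O[C@@H]1C[C@](C)(O)C[C@H]2[C@@H](C[C@@]3(C)O[C@@H]23)[C@@H]1C(C)C | intermediate
27 | (1R,3R,5S,6R,8R,9S,10S) 8,9-epoxy-1,3-diol | O[C@@H]1C[C@](C)(O)C[C@H]2[C@@H](C[C@@]3(C)O[C@@H]23)[C@@H]1C(C)C | intermediate
28 | 3-hydroxy-4-methoxybenzoic acid (isovanillic acid) | COc1ccc(C(=O)O)cc1O | starting material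
29 | tert-butyldimethylsilyl 3-(tert-butyldimethylsilyloxy)-4-methoxybenzoate | COc1ccc(C(=O)O[Si](C)(C)C(C)(C)C)cc1O[Si](C)(C)C(C)(C)C | intermediate
30 | 3-(tert-butyldimethylsilyloxy)-4-methoxybenzoic acid | COc1ccc(C(=O)O)cc1O[Si](C)(C)C(C)(C)C | intermediate
31 | 3-(tert-butyldimethylsilyloxy)-4-methoxybenzoic 2,4,6-trichlorobenzoic anhydride | COc1ccc(C(=O)OC(=O)c2c(Cl)cc(Cl)cc2Cl)cc1O[Si](C)(C)C(C)(C)C | intermediate
32 | C1 3-(tert-butyldimethylsilyloxy)-4-methoxybenzoate of epoxy diol 27 | COc1ccc(C(=O)O[C@@H]2C[C@](C)(O)C[C@H]3[C@@H](C[C@@]4(C)O[C@@H]34)[C@@H]2C(C)C)cc1O[Si](C)(C)C(C)(C)C | intermediate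
33 | CNP0106636.1, (1R,3R,5S,6R,8R,9S,10S) C1 3-hydroxy-4-methoxybenzoate of the 8,9-epoxy-3-hydroxy-3,8-dimethyl-10-isopropyl trans-hydroazulene | COc1ccc(C(=O)O[C@@H]2C[C@](C)(O)C[C@H]3[C@@H](C[C@@]4(C)O[C@@H]34)[C@@H]2C(C)C)cc1O | target

**Step count and risks**

Total step count: 19. Longest linear sequence: 18 steps (steps 1–16, 18 and 19).

Step 12 (key step). The silyl anion may alkylate at the chloride before the epoxide is consumed, or the silyl migration may stall. The relayed anion may also eliminate HCl or couple between molecules faster than it closes the seven-membered ring. The fallback separates the three events with classical dithiane chemistry. It sets out from 18: 2-lithio-1,3-dithiane (1,3-dithiane, n-BuLi, THF, −30 °C) opens the epoxide at C2 to give the hydroxy dithiane F1. Silylation (t-BuMe2SiOTf, 2,6-lutidine) gives the silyl ether F2. Deprotonation of the dithiane C–H (n-BuLi, THF/HMPA, −78 → 0 °C, high dilution) then effects a Corey–Seebach cycloalkylation at C4, which comes back to the route at 23.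

Step 14. Facial selectivity may be poor if the seven-membered ring does not hold the silyloxy group axial, and enolisation with loss of the silyloxy group may compete. The fallback builds the C3 carbinol by hydroxyl direction instead of steric approach control and sets out from 24. Wittig methylenation (Ph3PCH3Br, t-BuOK, THF) gives the exocyclic alkene F3, and Bu4NF gives the homoallylic alcohol F4. Epoxidation with VO(acac)2 and t-BuOOH, directed by the C1 hydroxyl, places oxygen on the same face and gives the spiro-epoxide F5. LiBHEt3 opens it at the methylene carbon to the diol F6, whose C3 hydroxyl is cis to the C1 hydroxyl by construction. Epoxidation of F6 under the conditions of step 15 comes back to the route at 27.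

Step 15. Catalyst control may be eroded if the substrate's own facial preference opposes it (mismatched pairing). The fallback is a halohydrin route that turns that preference to use, and sets out from 25. NBS in aqueous THF should place bromine on the face the substrate prefers (β), and water opens the bromonium ion anti at the tertiary C8 to give the bromohydrin F7. K2CO3 in MeOH closes it with inversion at C9 to the α-epoxide, coming back to the route at 26.

**Further compounds**

F1 | step 12 | (2R,3S)-3-[(1S,2S)-2-(chloromethyl)-4-methylcyclopent-3-en-1-yl]-1-(1,3-dithian-2-yl)-4-methylpentan-2-ol | O[C@H](CC1SCCCS1)[C@@H](C(C)C)[C@@H]2CC(C)=C[C@H]2CCl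
F2 | step 12 | tert-butyldimethylsilyl ether of F1 | CC(C)(C)[Si](C)(C)O[C@H](CC1SCCCS1)[C@@H](C(C)C)[C@@H]2CC(C)=C[C@H]2CCl
F3 | step 14 | (1R,5S,6R,10S) 3-methylidene hydroazulene with C1 tert-butyldimethylsilyl ether | CC(C)(C)[Si](C)(C)O[C@@H]1CC(=C)C[C@H]2[C@@H](CC(C)=C2)[C@@H]1C(C)C
F4 | step 14 | (1R,5S,6R,10S) 3-methylidene hydroazulen-1-ol | O[C@@H]1CC(=C)C[C@H]2[C@@H](CC(C)=C2)[C@@H]1C(C)C
F5 | step 14 | C3 spiro-oxirane of F4 with the epoxide oxygen cis to the C1 hydroxyl | O[C@@H]1C[C@@]2(CO2)C[C@H]3[C@@H](CC(C)=C3)[C@@H]1C(C)C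
F6 | step 14 | (1R,3R,5S,6R,10S) 3-methyl hydroazulene-1,3-diol with C8=C9 | O[C@@H]1C[C@](C)(O)C[C@H]2[C@@H](CC(C)=C2)[C@@H]1C(C)C
F7 | step 15 | 9β-bromo-8α-hydroxy bromohydrin of 25 | CC(C)(C)[Si](C)(C)O[C@@H]1C[C@](C)(O)C[C@H]2[C@@H](C[C@@](C)(O)[C@@H]2Br)[C@@H]1C(C)C
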